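Everything rests on cutting ring A at C8–C8a and C5–C4a. The oxygen-bearing run C5–C8 of that ring is the four-carbon unit of dimethyl squarate. C8a=C4a is the free enol-ether double bond of a 6-aryl-4-pyranone that already is ring C. The precursor is a 2,3,4-trimethoxycyclobutenone that carries this pyranone on C4, bound through the pyranone carbon next to the ring oxygen. Heating opens the four-membered ring to a dienylketene, which closes by 6π electrocyclization onto the pyranone CH and enolizes. One operation thus builds the hexasubstituted benzene with the 6,7,8-methoxy groups in place and only 5-OH free. Methylation and debenzylation finish the route.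

Key step: step 6

Assumption: flavone numbering (O1, C2, C3, C4, C4a, C5 to C8, C8a, primed positions on ring B) is used for 12 to 15; diketone 5 is drawn as its diketo tautomer; 9, 10 and 12 are racemates.

Step 1
Reactants: 1 4-(benzyloxy)benzoic acid
Product: 2 4-(benzyloxy)benzoyl chloride
Conditions: (COCl)2 (1.3 equiv), DMF (cat.), CH2Cl2, 0 °C to rt; concentrate, use crude
Reagents that add atoms: oxalyl chloride, O=C(Cl)C(=O)Cl
Why: Acid chloride formation through the chloroiminium species made from catalytic DMF runs under mild, gas-evolving conditions that do not touch the benzyl aryl ether.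

Step 2
Reactants: 2 4-(benzyloxy)benzoyl chloride; 3 (E)-4-methoxybut-3-en-2-one
Product: 5 (E)-1-[4-(benzyloxy)phenyl]-5-methoxypent-4-ene-1,3-dione, via lithium dienolate 4 (not isolated)
Conditions: 3 (2.0 equiv), LiHMDS (2.05 equiv), THF, −78 °C; then 2 (1.0 equiv) in THF, −78 to −20 °C; AcOH quench
Reagents that add atoms: none
Why: In this crossed Claisen C-acylation the methyl group is the only enolizable site of 3, so a single dienolate attacks the acyl chloride at carbon, while the second equivalent of the cheap enolate (not free amide, which would consume 2) deprotonates the more acidic 1,3-diketone and suppresses double acylation.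

Step 3
Reactants: 5 (E)-1-[4-(benzyloxy)phenyl]-5-methoxypent-4-ene-1,3-dione
Product: 6 2-[4-(benzyloxy)phenyl]-4H-pyran-4-one
Conditions: TFA (3 equiv), CH2Cl2, rt
Reagents that add atoms: none
Why: Acid-promoted 6-endo oxa-Michael addition of the aryl-ketone enol oxygen to the activated β-methoxyenone, followed by loss of methanol (addition–elimination cyclocondensation), is the standard closure of such diketo enol ethers to 4-pyranones, and a benzyl aryl ether tolerates TFA at room temperature.

Step 4
Reactants: 6 2-[4-(benzyloxy)phenyl]-4H-pyran-4-one; 7 dimethyl squarate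
Product: 9 4-{6-[4-(benzyloxy)phenyl]-4-oxo-4H-pyran-2-yl}-4-hydroxy-2,3-dimethoxycyclobut-2-en-1-one (racemic), via 6-lithiopyranone 8 (not isolated)
Conditions: TMPH (1.3 equiv), n-BuLi (1.25 equiv), THF, −78 to 0 °C, recool to −78 °C; 6 in THF added dropwise to the base, 15 min; cannulate into 7 (1.5 equiv), THF, −78 °C; AcOH in THF at −78 °C
Reagents that add atoms: none
Why: This is deprotonative lithiation followed by 1,2-carbonyl addition, in which the CH beside the ring oxygen is the most acidic ring position (as in the known C2 lithiation of chromones), the hindered amide cannot add to the pyranone, slow addition of 6 to excess base keeps unmetalated 6 away from 8, and organolithiums attack dialkyl squarates at a carbonyl at −78 °C, giving the carbinol centre as a racemate because the planar squarate has equivalent faces.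

Step 5
Reactants: 9 4-{6-[4-(benzyloxy)phenyl]-4-oxo-4H-pyran-2-yl}-4-hydroxy-2,3-dimethoxycyclobut-2-en-1-one (racemic)
Product: 10 4-{6-[4-(benzyloxy)phenyl]-4-oxo-4H-pyran-2-yl}-2,3,4-trimethoxycyclobut-2-en-1-one (racemic)
Conditions: MeI (10 equiv), Ag2O (2 equiv), 4 Å MS, CH2Cl2, rt, dark
Reagents that add atoms: iodomethane, CI
Why: Purdie-type O-methylation caps the tertiary cyclobutenol under nearly neutral conditions, so no free alkoxide builds up that could revert or cleave the ring, and it is preferred to methyl triflate, which would also alkylate the pyranone carbonyl to a pyrylium salt; the racemic centre is not touched.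

Step 6
Reactants: 10 4-{6-[4-(benzyloxy)phenyl]-4-oxo-4H-pyran-2-yl}-2,3,4-trimethoxycyclobut-2-en-1-one (racemic)
Product: 13 4'-(benzyloxy)-5-hydroxy-6,7,8-trimethoxyflavone, via dienylketene 11 (not isolated), via cyclohexadienone 12 (not isolated)
Conditions: degassed p-xylene (0.02 M), 138 °C, Ar
Reagents that add atoms: none
Why: Heating breaks the C1–C4 σ bond of 10 in a conrotatory 4π electrocyclic opening to dienylketene 11, which erases the racemic quaternary centre. The selectivity that matters is torquoselectivity, and it is secured by the lone-pair donor OMe on the breaking carbon, which turns outward so that the pyranonyl group turns inward and lies cis to the ketene (Z geometry in 11). Ring A, a six-membered carbocycle, then closes by disrotatory 6π electrocyclization in which the ketene carbon (future C5) bonds to the pyranone CH beside the attachment carbon (future C4a), giving the ring-fused dienone 12. Site selectivity is fixed by the substrate, because the attachment carbon (future C8a) has the ring oxygen as its other neighbour, so only one carbon terminus exists, and that carbon is the nucleophilic α-position of a vinylogous ester, matched in polarity to the electrophilic ketene. The only new stereocentre, C4a-H of 12, arises racemic with no controlling element and vanishes at once, since this hydrogen sits between two carbonyl groups and shifts to oxygen to give the chelated 5-phenol 13, which makes the cascade irreversible. The closest known reaction type is the Moore rearrangement of squarate-derived 4-alkenyl- and 4-heteroaryl-4-alkoxycyclobutenones to annulated monoprotected hydroquinones, and having O8 already methylated avoids an air-sensitive 5,8-hydroquinone.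

Step 7
Reactants: 13 4'-(benzyloxy)-5-hydroxy-6,7,8-trimethoxyflavone
Product: 14 4'-(benzyloxy)-5,6,7,8-tetramethoxyflavone
Conditions: Me2SO4 (3 equiv), K2CO3 (5 equiv), acetone, reflux
Reagents that add atoms: dimethyl sulfate, COS(=O)(=O)OC
Why: Williamson-type O-methylation with excess carbonate and dimethyl sulfate in refluxing acetone is the standard way to overcome the hydrogen bond between 5-OH and the C4 carbonyl of flavones, and 13 has no other acidic site.

Step 8
Reactants: 14 4'-(benzyloxy)-5,6,7,8-tetramethoxyflavone
Product: 15 4'-hydroxy-5,6,7,8-tetramethoxyflavone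
Conditions: H2 (1 atm), 10% Pd/C, EtOAc–MeOH, rt, stopped after one equivalent of H2
Reagents that add atoms: none
Why: Catalytic hydrogenolysis cleaves only the benzylic C–O bond, since aryl methyl ethers are inert and the conjugated C2=C3 bond of a flavone is reduced far more slowly at one atmosphere and room temperature, whereas Lewis-acid debenzylation is avoided because it would strip the 5-OMe group.

Compound list
1 | 4-(benzyloxy)benzoic acid | O=C(O)c1ccc(OCc2ccccc2)cc1 | starting material
2 | 4-(benzyloxy)benzoyl chloride | O=C(Cl)c1ccc(OCc2ccccc2)cc1 | intermediate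
3 | (E)-4-methoxybut-3-en-2-one | CO/C=C/C(C)=O | starting material
4 | lithium (E)-4-methoxybuta-1,3-dien-2-olate | CO/C=C/C(=C)O[Li] | intermediate
5 | (E)-1-[4-(benzyloxy)phenyl]-5-methoxypent-4-ene-1,3-dione | CO/C=C/C(=O)CC(=O)c1ccc(OCc2ccccc2)cc1 | intermediate
6 | 2-[4-(benzyloxy)phenyl]-4H-pyran-4-one | O=c1ccoc(-c2ccc(OCc3ccccc3)cc2)c1 | intermediate
7 | dimethyl squarate (3,4-dimethoxycyclobut-3-ene-1,2-dione) | COC1=C(OC)C(=O)C1=O | starting material
8 | 2-[4-(benzyloxy)phenyl]-6-lithio-4H-pyran-4-one | [Li]c1cc(=O)cc(-c2ccc(OCc3ccccc3)cc2)o1 | intermediate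
9 | 4-{6-[4-(benzyloxy)phenyl]-4-oxo-4H-pyran-2-yl}-4-hydroxy-2,3-dimethoxycyclobut-2-en-1-one (racemic) | COC1=C(OC)C(O)(c2cc(=O)cc(-c3ccc(OCc4ccccc4)cc3)o2)C1=O | intermediate
10 | 4-{6-[4-(benzyloxy)phenyl]-4-oxo-4H-pyran-2-yl}-2,3,4-trimethoxycyclobut-2-en-1-one (racemic) | COC1=C(OC)C(OC)(c2cc(=O)cc(-c3ccc(OCc4ccccc4)cc3)o2)C1=O | intermediate
11 | (Z)-4-{6-[4-(benzyloxy)phenyl]-4-oxo-4H-pyran-2-yl}-2,3,4-trimethoxybuta-1,3-dien-1-one | O=C=C(OC)/C(OC)=C(\c1cc(=O)cc(-c2ccc(OCc3ccccc3)cc2)o1)OC | intermediate
12 | 2-[4-(benzyloxy)phenyl]-6,7,8-trimethoxy-4aH-chromene-4,5-dione (racemic) | COC1=C(OC)C(=O)C2C(=O)C=C(c3ccc(OCc4ccccc4)cc3)OC2=C1OC | intermediate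
13 | 4'-(benzyloxy)-5-hydroxy-6,7,8-trimethoxyflavone | COc1c(OC)c(O)c2c(=O)cc(-c3ccc(OCc4ccccc4)cc3)oc2c1OC | intermediate
14 | 4'-(benzyloxy)-5,6,7,8-tetramethoxyflavone | COc1c(OC)c(OC)c2c(=O)cc(-c3ccc(OCc4ccccc4)cc3)oc2c1OC | intermediate
15 | 4'-hydroxy-5,6,7,8-tetramethoxyflavone | COc1c(OC)c(OC)c2c(=O)cc(-c3ccc(O)cc3)oc2c1OC | target

Total step count: 8
Longest linear sequence: 8 steps (1 to 15)

Steps most likely to fail

Step 4. Three processes may interfere:
- conjugate self-addition of the lithiated pyranone to pyranone that is not yet metalated;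
- competing deprotonation at a CH next to the carbonyl, followed by ring fragmentation;
- proton shuffling before the squarate is reached.

The fallback sets out from 6 and comes back at 9. It replaces deprotonation with a lithium amide by halogen–magnesium exchange on an isolated halide. Compound 6 would be zincated beside the ring oxygen with TMP2Zn·2MgCl2·2LiCl (THF, −30 °C), the mixed amide type known to metalate chromones at that position. This gives bis{6-[4-(benzyloxy)phenyl]-4-oxo-4H-pyran-2-yl}zinc F1, a carbon–zinc species too mild to self-condense. Iodine then converts it into 2-[4-(benzyloxy)phenyl]-6-iodo-4H-pyran-4-one F2, which can be purified and whose regiochemistry can be checked. Exchange with iPrMgCl·LiCl (THF, −78 °C) should give {6-[4-(benzyloxy)phenyl]-4-oxo-4H-pyran-2-yl}magnesium chloride F3 with no amine and no unmetalated pyranone present. Adding F3 to 7 and quenching with mild acid gives 9.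

Step 6. The electrocyclization onto the cross-conjugated pyranone double bond may be slower than ketene dimerization, acylation of the product phenol by the ketene, or thermal decay of the substrate.

The fallback sets out from 2 and comes back at 14. Ring A is bought instead of built, and ring C is closed last. Commercial 2'-hydroxy-3',4',5',6'-tetramethoxyacetophenone F4 would be O-acylated with 2 (pyridine, DMAP cat., CH2Cl2) to 2-acetyl-3,4,5,6-tetramethoxyphenyl 4-(benzyloxy)benzoate F5. Baker–Venkataraman acyl migration (KOH, pyridine, 50 °C) would give 1-[4-(benzyloxy)phenyl]-3-(2-hydroxy-3,4,5,6-tetramethoxyphenyl)propane-1,3-dione F6. Cyclodehydration (p-TsOH cat., toluene, reflux) would then deliver 14.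

Step 5. Alkylation of the hindered tertiary carbinol may be sluggish, the cyclobutenol may revert or cleave on the basic oxide surface, and the pyranone carbonyl may be alkylated.

The fallback sets out from 9 and comes back at 14. It drops the separate protection. The free alcohol 9 would be heated in degassed p-xylene under argon, and the same Moore cascade should give 4'-(benzyloxy)-5,8-dihydroxy-6,7-dimethoxyflavone F7. This would be kept under inert gas and methylated on both phenols at once (Me2SO4, K2CO3, acetone, reflux) to give 14.

Further compounds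
F1 | step 4 | bis{6-[4-(benzyloxy)phenyl]-4-oxo-4H-pyran-2-yl}zinc | O=c1cc([Zn]c2cc(=O)cc(-c3ccc(OCc4ccccc4)cc3)o2)oc(-c2ccc(OCc3ccccc3)cc2)c1
F2 | step 4 | 2-[4-(benzyloxy)phenyl]-6-iodo-4H-pyran-4-one | O=c1cc(I)oc(-c2ccc(OCc3ccccc3)cc2)c1
F3 | step 4 | {6-[4-(benzyloxy)phenyl]-4-oxo-4H-pyran-2-yl}magnesium chloride | O=c1cc([Mg]Cl)oc(-c2ccc(OCc3ccccc3)cc2)c1
F4 | step 6 | 2'-hydroxy-3',4',5',6'-tetramethoxyacetophenone (bought) | CC(=O)c1c(O)c(OC)c(OC)c(OC)c1OC
F5 | step 6 | 2-acetyl-3,4,5,6-tetramethoxyphenyl 4-(benzyloxy)benzoate | CC(=O)c1c(OC)c(OC)c(OC)c(OC)c1OC(=O)c1ccc(OCc2ccccc2)cc1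
F6 | step 6 | 1-[4-(benzyloxy)phenyl]-3-(2-hydroxy-3,4,5,6-tetramethoxyphenyl)propane-1,3-dione | O=C(CC(=O)c1c(O)c(OC)c(OC)c(OC)c1OC)c1ccc(OCc2ccccc2)cc1
F7 | step 5 | 4'-(benzyloxy)-5,8-dihydroxy-6,7-dimethoxyflavone | COc1c(OC)c(O)c2c(=O)cc(-c3ccc(OCc4ccccc4)cc3)oc2c1O
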